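**Retrosynthetic overview**

- The malonate diester is cut at both ester C–O bonds into malonyl dichloride and two molecules of (E)-labd-13-ene-8α,15-diol. The C11–C12 bond of that diol is cut into a drimane C11 nucleophile and a C12–C16 (E)-allylic chloride made from prenol.
- The drimane-8α,11-diol unit comes from drimenol (α-epoxidation of C7=C8, hydride opening at C7). Drimenol comes from the C9 ketone by methylenation and hydroboration from the α face.
- Ring A (C1, C2, C3, C4, C5, C10) is closed onto an intact ring B through the C3–C4 bond by a hydrogen-atom-transfer radical cyclization onto a vinyl sulfone; the sulfonyl group is removed afterwards.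
- Feature on which the strategy rests: ring B (C5–C10) carries the C8 methyl next to C9, and C5 carries the gem-dimethyl carbon C4. This is the carbon pattern of (R)-carvone: its carbonyl is C9, its α′ carbon is C10, its isopropenyl carbon is C4, and its stereocentre is C5 (H-5α).
- Ring order: ring B from the chiral pool, then ring A (step 5).

Key step: step 5

Remark: C6 of compound 8 and the sulfone-bearing C2 of compounds 11–15 are carried as epimer mixtures, because both centres are erased later (steps 4 and 8).

**Route**

Step 1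
Reactants: 1 phenyl vinyl sulfone; 2 formaldehyde
Product: 3 2-(phenylsulfonyl)prop-2-en-1-ol
Conditions: 37% aq. HCHO, DABCO (0.3 equiv), THF, rt
Reagents that add atoms: none
Why: Morita–Baylis–Hillman hydroxymethylation, in which DABCO adds to the vinyl sulfone and the α-sulfonyl carbanion captures formaldehyde before the amine is expelled, a reaction type established for aryl vinyl sulfones and aldehydes.

Step 2
Reactants: 3 2-(phenylsulfonyl)prop-2-en-1-ol
Product: 4 3-bromo-2-(phenylsulfonyl)prop-1-ene
Conditions: PBr3, Et2O, 0 °C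
Reagents that add atoms: phosphorus tribromide, BrP(Br)Br
Why: Bromination of a primary allylic alcohol with PBr3, where direct and allylic substitution are degenerate in this symmetric allyl system and give the same bromomethyl vinyl sulfone.

Step 3
Reactants: 5 (R)-(−)-carvone; 6 iodomethane
Product: 8 (5R)-2,6-dimethyl-5-(prop-1-en-2-yl)cyclohex-2-en-1-one (6-methylcarvone; C6 epimers), via carvone lithium dienolate 7 (not isolated)
Conditions: LiN(iPr)2, THF, −78 °C; MeI, −78 → 0 °C
Reagents that add atoms: none
Why: Kinetic α′-deprotonation of the enone gives the cross-conjugated dienolate, which is C-methylated (enolate alkylation); the new C6 centre need not be controlled because it is re-enolized in step 4.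

Step 4
Reactants: 8 6-methylcarvone; 4 3-bromo-2-(phenylsulfonyl)prop-1-ene
Product: 10 (5S,6S)-2,6-dimethyl-6-[2-(phenylsulfonyl)prop-2-en-1-yl]-5-(prop-1-en-2-yl)cyclohex-2-en-1-one, via methylcarvone lithium enolate 9 (not isolated)
Conditions: LiN(iPr)2, THF, −78 °C; 4 (1.3 equiv), −78 → −20 °C
Reagents that add atoms: none
Why: The tetrasubstituted α′-enolate attacks the bromomethyl vinyl sulfone by conjugate addition–bromide elimination (SN2′-type enolate alkylation) on the face anti to the C5 isopropenyl group, which sets the quaternary centre (future C10) with the methyl cis and the sulfonylallyl arm trans to isopropenyl.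

Step 5
Reactants: 10 (5S,6S)-2,6-dimethyl-6-[2-(phenylsulfonyl)prop-2-en-1-yl]-5-(prop-1-en-2-yl)cyclohex-2-en-1-one
Product: 11 (4aS,8aS)-2,5,5,8a-tetramethyl-7-(phenylsulfonyl)-4a,5,6,7,8,8a-hexahydronaphthalen-1(4H)-one (2-(phenylsulfonyl)-11-nordrim-7-en-9-one; C2 epimers)
Conditions: Fe(acac)3 (0.5 equiv), PhSiH3 (2.5 equiv), EtOH/(CH2OH)2, 0.02 M, 60 °C
Reagents that add atoms: none
Why: An iron hydride formed from Fe(acac)3 and PhSiH3 in ethanol gives a hydrogen atom to the terminal CH2 of the isopropenyl group, and the tertiary C4 radical so formed, which already holds both future methyl groups, adds to the unsubstituted CH2 terminus (C3) of the vinyl sulfone; the α-sulfonyl radical at C2 is then reduced by divalent iron and protonated by the solvent. The closest known reaction type is the iron-hydride HAT-initiated reductive coupling of a donor alkene with an electron-poor acceptor such as a vinyl sulfone, run here intramolecularly to build a quaternary carbon. Ring A (C1, C2, C3, C4, C5, C10) closes by 6-endo-trig radical cyclization through the new C3–C4 bond. No stereocentre of the target is created: C4 is a gem-dimethyl carbon, the C2 sulfone centre forms as an epimer mixture that step 8 erases, and the trans ring fusion follows from the anti arms on C5 and C10 fixed in step 4, which can bridge only diequatorially. The step needs hydrogen-atom transfer to the electron-rich 1,1-disubstituted alkene in preference to the vinyl sulfone and the enone, and 6-endo in preference to 5-exo closure; the donor character of the isopropenyl group secures the first, and the sulfonyl group on the internal alkene carbon secures the second, since attack at the CH2 terminus is polarity-matched, sterically open and leads to the stabilized α-sulfonyl radical.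

Step 6
Reactants: 11 2-(phenylsulfonyl)-11-nordrim-7-en-9-one
Product: 13 2-(phenylsulfonyl)drima-7,9(11)-diene (C2 epimers), via silylmethyl carbinol 12 (not isolated)
Conditions: Me3SiCH2Li (3 equiv), CeCl3 (3 equiv), THF, −78 → 0 °C; H2O; crude carbinol, KH, THF, 0 °C → rt
Reagents that add atoms: (trimethylsilyl)methyllithium, [Li]C[Si](C)(C)C
Why: Peterson olefination, in which the weakly basic organocerium reagent adds 1,2 to the hindered, non-enolizable C9 carbonyl and the potassium alkoxide of the β-hydroxysilane loses silanolate by syn-elimination to give the exocyclic C9=C11 methylene, the carbinol configuration being of no consequence.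

Step 7
Reactants: 13 2-(phenylsulfonyl)drima-7,9(11)-diene
Product: 15 2-(phenylsulfonyl)drim-7-en-11-ol (9α-H; C2 epimers), via B-alkyl-9-BBN adduct 14 (not isolated)
Conditions: 9-BBN, THF, 0 °C → rt; NaOH, H2O2, 0 °C → rt
Reagents that add atoms: hydrogen peroxide, OO
Why: Hydroboration–oxidation, in which 9-BBN places boron on the unhindered terminal C11 in preference to the trisubstituted C7=C8 bond and delivers hydrogen to C9 from the α face, anti to the axial C10 methyl group, so that oxidation with retention gives the 9α-H, 9β-CH2OH (drimenol) configuration.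

Step 8
Reactants: 15 2-(phenylsulfonyl)drim-7-en-11-ol
Product: 16 (−)-drimenol (drim-7-en-11-ol)
Conditions: Na/Hg (6%), Na2HPO4, MeOH/THF, −20 °C → rt
Reagents that add atoms: none
Why: Reductive desulfonylation of a secondary alkyl phenyl sulfone by electron transfer from Na/Hg in buffered methanol cleaves the C2–S bond and removes the only uncontrolled stereocentre, while the isolated trisubstituted alkene and the alcohol are inert.

Step 9
Reactants: 16 drimenol
Product: 17 7α,8α-epoxydriman-11-ol
Conditions: mCPBA, NaHCO3, CH2Cl2, 0 °C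
Reagents that add atoms: mCPBA, OOC(=O)c1cccc(Cl)c1
Why: Prilezhaev epoxidation of the trisubstituted C7=C8 alkene should occur on the α face, because the axial C10 methyl group shields the β face, and this sets C7 and C8 as the 7α,8α-epoxide.

Step 10
Reactants: 17 7α,8α-epoxydriman-11-ol
Product: 18 drimane-8α,11-diol
Conditions: LiAlH4, THF, reflux
Reagents that add atoms: none
Why: Hydride opens the epoxide by SN2 attack at the less substituted C7 from the β face, leaving the C8–O bond untouched, so that the 8α tertiary alcohol with a β C8 methyl results.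

Step 11
Reactants: 18 drimane-8α,11-diol
Product: 19 11-iododriman-8α-ol
Conditions: PPh3, I2, imidazole, PhMe/MeCN, rt → 60 °C
Reagents that add atoms: iodine, II
Why: Garegg–Samuelsson (Appel-type) iodination converts only the primary C11 alcohol, by way of its alkoxyphosphonium salt and SN2 displacement by iodide, since the hindered tertiary 8α-hydroxyl does not react under the buffered conditions.

Step 12
Reactants: 19 11-iododriman-8α-ol
Product: 20 11-iodo-8α-(trimethylsilyloxy)drimane
Conditions: Me3SiOTf, 2,6-lutidine, CH2Cl2, −78 → 0 °C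
Reagents that add atoms: trimethylsilyl triflate, C[Si](C)(C)OS(=O)(=O)C(F)(F)F
Why: Silylation of the tertiary alcohol with a silyl triflate removes the acidic proton and blocks Grob-type fragmentation of the γ-hydroxy iodide ahead of organomagnesium formation.

Step 13
Reactants: 21 prenol (3-methylbut-2-en-1-ol)
Product: 22 tert-butyldimethyl[(3-methylbut-2-en-1-yl)oxy]silane
Conditions: t-BuMe2SiCl, imidazole, CH2Cl2, rt
Reagents that add atoms: tert-butyldimethylsilyl chloride, CC(C)(C)[Si](C)(C)Cl
Why: Standard imidazole-mediated silylation of a primary allylic alcohol.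

Step 14
Reactants: 22 tert-butyldimethyl[(3-methylbut-2-en-1-yl)oxy]silane
Product: 23 (E)-4-[(tert-butyldimethylsilyl)oxy]-2-methylbut-2-en-1-ol
Conditions: SeO2 (0.1 equiv), t-BuOOH, salicylic acid (cat.), CH2Cl2, rt, stopped short of full conversion
Reagents that add atoms: tert-butyl hydroperoxide, CC(C)(C)OO
Why: Sharpless-type allylic oxidation with catalytic SeO2 (ene reaction, then [2,3]-sigmatropic shift) hydroxylates the methyl group trans to the CH2OSi chain, which fixes the (E)-geometry of the future C13=C14 bond.

Step 15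
Reactants: 23 (E)-4-[(tert-butyldimethylsilyl)oxy]-2-methylbut-2-en-1-ol
Product: 24 (E)-tert-butyl[(4-chloro-3-methylbut-2-en-1-yl)oxy]dimethylsilane
Conditions: PPh3, CCl4, reflux
Reagents that add atoms: carbon tetrachloride, ClC(Cl)(Cl)Cl
Why: Appel chlorination turns primary allylic alcohols into the unrearranged allylic chlorides with retention of alkene geometry under neutral conditions that leave the silyl ether intact.

Step 16
Reactants: 20 11-iodo-8α-(trimethylsilyloxy)drimane; 24 (E)-tert-butyl[(4-chloro-3-methylbut-2-en-1-yl)oxy]dimethylsilane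
Product: 26 (E)-15-[(tert-butyldimethylsilyl)oxy]-8α-(trimethylsilyloxy)labd-13-ene, via C11 Grignard reagent 25 (not isolated)
Conditions: Mg turnings (I2-activated), THF, rt → 40 °C; then 24 (1.5 equiv), Li2CuCl4 (5 mol%), THF, −40 → 0 °C
Reagents that add atoms: none
Why: Magnesium inserts into the primary C–I bond, and Kochi-type Li2CuCl4-catalysed coupling of the Grignard reagent with the primary allylic chloride in THF proceeds with α (SN2) regioselectivity and retention of the (E)-alkene to form the C11–C12 bond, the hindered β-branched nucleophile further disfavouring attack at the γ-carbon.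

Step 17
Reactants: 26 (E)-15-[(tert-butyldimethylsilyl)oxy]-8α-(trimethylsilyloxy)labd-13-ene
Product: 27 (E)-labd-13-ene-8α,15-diol
Conditions: Bu4NF, THF, rt
Reagents that add atoms: none
Why: Fluoride cleaves both the primary TBS ether and the tertiary TMS ether and leaves the trisubstituted alkene untouched.

Step 18
Reactants: 27 (E)-labd-13-ene-8α,15-diol (2 equiv); 28 malonyl dichloride
Product: 30 bis[(E)-8α-hydroxylabd-13-en-15-yl] malonate (CNP0254645.1), via malonyl half-ester chloride 29 (not isolated)
Conditions: malonyl dichloride (0.5 equiv), pyridine, CH2Cl2, −20 → 0 °C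
Reagents that add atoms: none
Why: Pyridine-mediated esterification of the primary allylic alcohol with the acid chloride takes place twice on malonyl dichloride, the hindered tertiary 8α-hydroxyl being inert, and gives the symmetric diester.

**Compound list**

1 | phenyl vinyl sulfone | C=CS(=O)(=O)c1ccccc1 | starting material
2 | formaldehyde | C=O | starting material
3 | 2-(phenylsulfonyl)prop-2-en-1-ol | OCC(=C)S(=O)(=O)c1ccccc1 | intermediate
4 | 3-bromo-2-(phenylsulfonyl)prop-1-ene | BrCC(=C)S(=O)(=O)c1ccccc1 | intermediate
5 | (R)-(−)-carvone | O=C1C[C@H](C(C)=C)CC=C1C | starting material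
6 | iodomethane | CI | starting material
7 | carvone lithium dienolate (α′-enolate) | [Li]OC1=C[C@H](C(C)=C)CC=C1C | intermediate
8 | (5R)-2,6-dimethyl-5-(prop-1-en-2-yl)cyclohex-2-en-1-one (6-methylcarvone, C6 epimers) | O=C1C(C)[C@H](C(C)=C)CC=C1C | intermediate
9 | lithium enolate of 6-methylcarvone | [Li]OC1=C(C)[C@H](C(C)=C)CC=C1C | intermediate
10 | (5S,6S)-2,6-dimethyl-6-[2-(phenylsulfonyl)prop-2-en-1-yl]-5-(prop-1-en-2-yl)cyclohex-2-en-1-one | O=C1[C@@](C)(CC(=C)S(=O)(=O)c2ccccc2)[C@H](C(C)=C)CC=C1C | intermediate
11 | (4aS,8aS)-2,5,5,8a-tetramethyl-7-(phenylsulfonyl)-4a,5,6,7,8,8a-hexahydronaphthalen-1(4H)-one (2-(phenylsulfonyl)-11-nordrim-7-en-9-one, C2 epimers) | O=C1[C@@]2(C)CC(S(=O)(=O)c3ccccc3)CC(C)(C)[C@@H]2CC=C1C | intermediate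
12 | 2-(phenylsulfonyl)-9-[(trimethylsilyl)methyl]-11-nordrim-7-en-9-ol (C2 and C9 epimers) | C[Si](C)(C)CC1(O)[C@@]2(C)CC(S(=O)(=O)c3ccccc3)CC(C)(C)[C@@H]2CC=C1C | intermediate
13 | 2-(phenylsulfonyl)drima-7,9(11)-diene (C2 epimers) | C=C1[C@@]2(C)CC(S(=O)(=O)c3ccccc3)CC(C)(C)[C@@H]2CC=C1C | intermediate
14 | B-[2-(phenylsulfonyl)drim-7-en-11-yl]-9-borabicyclo[3.3.1]nonane (9α-H) | C(B1C2CCCC1CCC2)[C@@H]1[C@@]2(C)CC(S(=O)(=O)c3ccccc3)CC(C)(C)[C@@H]2CC=C1C | intermediate
15 | 2-(phenylsulfonyl)drim-7-en-11-ol (9α-H, C2 epimers) | OC[C@@H]1[C@@]2(C)CC(S(=O)(=O)c3ccccc3)CC(C)(C)[C@@H]2CC=C1C | intermediate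
16 | (−)-drimenol, [(1S,4aS,8aS)-2,5,5,8a-tetramethyl-1,4,4a,5,6,7,8,8a-octahydronaphthalen-1-yl]methanol | OC[C@@H]1[C@@]2(C)CCCC(C)(C)[C@@H]2CC=C1C | intermediate
17 | 7α,8α-epoxydriman-11-ol | OC[C@@H]1[C@@]2(C)CCCC(C)(C)[C@@H]2C[C@H]3O[C@@]13C | intermediate
18 | drimane-8α,11-diol | OC[C@@H]1[C@@]2(C)CCCC(C)(C)[C@@H]2CC[C@@]1(C)O | intermediate
19 | 11-iododriman-8α-ol | IC[C@@H]1[C@@]2(C)CCCC(C)(C)[C@@H]2CC[C@@]1(C)O | intermediate
20 | 11-iodo-8α-(trimethylsilyloxy)drimane | IC[C@@H]1[C@@]2(C)CCCC(C)(C)[C@@H]2CC[C@@]1(C)O[Si](C)(C)C | intermediate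
21 | prenol (3-methylbut-2-en-1-ol) | CC(C)=CCO | starting material
22 | tert-butyldimethyl[(3-methylbut-2-en-1-yl)oxy]silane | CC(C)=CCO[Si](C)(C)C(C)(C)C | intermediate
23 | (E)-4-[(tert-butyldimethylsilyl)oxy]-2-methylbut-2-en-1-ol | OC/C(C)=C/CO[Si](C)(C)C(C)(C)C | intermediate
24 | (E)-tert-butyl[(4-chloro-3-methylbut-2-en-1-yl)oxy]dimethylsilane | ClC/C(C)=C/CO[Si](C)(C)C(C)(C)C | intermediate
25 | [8α-(trimethylsilyloxy)driman-11-yl]magnesium iodide | I[Mg]C[C@@H]1[C@@]2(C)CCCC(C)(C)[C@@H]2CC[C@@]1(C)O[Si](C)(C)C | intermediate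
26 | (E)-15-[(tert-butyldimethylsilyl)oxy]-8α-(trimethylsilyloxy)labd-13-ene | C/C(=C\CO[Si](C)(C)C(C)(C)C)CC[C@@H]1[C@@]2(C)CCCC(C)(C)[C@@H]2CC[C@@]1(C)O[Si](C)(C)C | intermediate
27 | (E)-labd-13-ene-8α,15-diol | C/C(=C\CO)CC[C@@H]1[C@@]2(C)CCCC(C)(C)[C@@H]2CC[C@@]1(C)O | intermediate
28 | malonyl dichloride | O=C(Cl)CC(=O)Cl | starting material
29 | (E)-8α-hydroxylabd-13-en-15-yl 3-chloro-3-oxopropanoate | C/C(=C\COC(=O)CC(=O)Cl)CC[C@@H]1[C@@]2(C)CCCC(C)(C)[C@@H]2CC[C@@]1(C)O | intermediate
30 | bis[(E)-8α-hydroxylabd-13-en-15-yl] malonate (CNP0254645.1) | C/C(=C\COC(=O)CC(=O)OC/C=C(\C)CC[C@@H]1[C@@]2(C)CCCC(C)(C)[C@@H]2CC[C@@]1(C)O)CC[C@@H]1[C@@]2(C)CCCC(C)(C)[C@@H]2CC[C@@]1(C)O | target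

**Step count and risk**

Total step count: 18. Longest linear sequence: 14 steps (steps 1, 2, 4–12, 16–18, from phenyl vinyl sulfone); 13 steps from (R)-carvone.

Steps most likely to fail:

Step 5 (key step). The tertiary C4 radical may be reduced by a second hydrogen-atom transfer before it cyclizes (net hydrogenation of the isopropenyl group), or hydrogen-atom transfer to the enone may compete. The fallback generates the same radical by halogen abstraction instead of hydrogen-atom transfer. It sets out from 10: Markovnikov addition of HBr (33% in AcOH, 0 °C) to the isopropenyl group gives the tertiary bromide of 10 (C(CH3)2Br in place of isopropenyl) F1. Slow addition of Bu3SnH/AIBN in refluxing benzene then forms the C4 radical at low hydride concentration, which closes 6-endo onto the vinyl sulfone. The route is rejoined at 11.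

Step 16. Magnesium insertion into the hindered, β-branched iodide may be slow and accompanied by Wurtz coupling or reduction, and the copper-mediated allylic substitution may leak to attack at the γ-carbon (C14), giving a branched terminal alkene. The fallback replaces the organometallic coupling by a sulfone-carbanion alkylation. It sets out from 20: displacement of iodide with PhSO2Na (DMF, 80 °C) gives 11-(phenylsulfonyl)-8α-(trimethylsilyloxy)drimane F2. Deprotonation with n-BuLi (THF/HMPA, −78 °C) and alkylation with chloride 24, which occurs by direct SN2 at the primary allylic carbon with retention of alkene geometry, gives the C11-sulfonyl labdene bis-silyl ether F3 (C11 epimers). Reductive desulfonylation with Na/Hg (Na2HPO4, MeOH) returns to the route at 26.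

Step 6. Deprotonation α to the sulfonyl group may consume the organometallic, and the carbanion so formed may retard 1,2-addition at the hindered C9 carbonyl, so that conversion stalls. The fallback removes the sulfone before the olefination. It sets out from 11: Luche reduction (NaBH4, CeCl3·7H2O, MeOH, 0 °C) gives 2-(phenylsulfonyl)-11-nordrim-7-en-9-ol F4. Na/Hg desulfonylation gives 11-nordrim-7-en-9-ol F5, and oxidation with MnO2 (CH2Cl2) gives the sulfone-free enone 11-nordrim-7-en-9-one F6. Peterson methylenation (Me3SiCH2Li, CeCl3; then KH) then meets no acidic C–H and gives drima-7,9(11)-diene F7. Its 9-BBN hydroboration–oxidation, as in step 7, leads directly to drimenol, and the route is rejoined at 16.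

Further compounds
F1 | step 5 | tertiary bromide of 10, 5-(2-bromopropan-2-yl)-2,6-dimethyl-6-[2-(phenylsulfonyl)prop-2-en-1-yl]cyclohex-2-en-1-one | O=C1[C@@](C)(CC(=C)S(=O)(=O)c2ccccc2)[C@H](C(C)(C)Br)CC=C1C
F2 | step 16 | 11-(phenylsulfonyl)-8α-(trimethylsilyloxy)drimane | O=S(=O)(C[C@@H]1[C@@]2(C)CCCC(C)(C)[C@@H]2CC[C@@]1(C)O[Si](C)(C)C)c1ccccc1
F3 | step 16 | (E)-15-[(tert-butyldimethylsilyl)oxy]-11-(phenylsulfonyl)-8α-(trimethylsilyloxy)labd-13-ene (C11 epimers) | C/C(=C\CO[Si](C)(C)C(C)(C)C)CC(S(=O)(=O)c1ccccc1)[C@@H]1[C@@]2(C)CCCC(C)(C)[C@@H]2CC[C@@]1(C)O[Si](C)(C)C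
F4 | step 6 | 2-(phenylsulfonyl)-11-nordrim-7-en-9-ol (C2 and C9 epimers) | OC1[C@@]2(C)CC(S(=O)(=O)c3ccccc3)CC(C)(C)[C@@H]2CC=C1C
F5 | step 6 | 11-nordrim-7-en-9-ol (C9 epimers) | OC1[C@@]2(C)CCCC(C)(C)[C@@H]2CC=C1C
F6 | step 6 | 11-nordrim-7-en-9-one | O=C1[C@@]2(C)CCCC(C)(C)[C@@H]2CC=C1C
F7 | step 6 | drima-7,9(11)-diene | C=C1[C@@]2(C)CCCC(C)(C)[C@@H]2CC=C1C
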